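**Assumption:** the target has no stereocentre and no stereogenic axis (it is achiral), so "single enantiomer" needs no stereocontrol; the route delivers the one constitution given.

## Retrosynthetic overview

1. Target 9 ⇐ chelation-directed O-demethylation of the ring B 2-methoxy depside 8.
2. 8 ⇐ one-step C–C/C–O union at the ring B aryl–C(=O) bond: aryl iodide 4 plus aryl formate 6. Both carbons joined are electrophilic by nature; the formate carbon serves as an aryloxycarbonyl anion (d1) equivalent under palladium catalysis.
3. 4 ⇐ iodination of 3 ⇐ directed lithiation/chlorination of 3,5-dimethoxytoluene 1; 6 ⇐ O-formylation of methyl orsellinate 5.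
4. No ring is formed: ring B is bought as 1 and ring A as 5.

## Route

**Step 1**
Reactants: 1 3,5-dimethoxytoluene
Product: 3 2-chloro-1,3-dimethoxy-5-methylbenzene, via 4-lithio-3,5-dimethoxytoluene 2 (not isolated)
Conditions: n-BuLi (1.1 equiv), THF, 0 °C → rt, 2 h; then C2Cl6 (1.2 equiv), −78 °C → rt
Reagents that add atoms: hexachloroethane, ClC(Cl)(Cl)C(Cl)(Cl)Cl (the Cl of 3); n-butyllithium, [Li]CCCC (the Li of 2 only)
Why: Directed ortho-metalation followed by electrophilic chlorination: the C–H flanked by both methoxy groups is the most acidic, doubly coordinated site, so lithiation occurs only there and C2Cl6 transfers chlorine to the aryllithium; no stereocentre is formed.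

**Step 2**
Reactants: 3 2-chloro-1,3-dimethoxy-5-methylbenzene
Product: 4 2-chloro-4-iodo-1,3-dimethoxy-5-methylbenzene
Conditions: NIS (1.05 equiv), TFA (10 mol%), MeCN, rt, dark
Reagents that add atoms: N-iodosuccinimide, O=C1CCC(=O)N1I
Why: Electrophilic aromatic iodination (SEAr): the two open ring positions are equivalent by symmetry and each is ortho to one methoxy group and para to the other, so one equivalent of NIS gives a single regioisomer.

**Step 3**
Reactants: 5 methyl orsellinate (methyl 2,4-dihydroxy-6-methylbenzoate)
Product: 6 methyl 4-(formyloxy)-2-hydroxy-6-methylbenzoate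
Conditions: HCO2H/Ac2O (2 equiv each, 60 °C, 1 h, then cooled); 5, NaOAc (cat.), toluene, 0 °C → rt; used after short filtration
Reagents that add atoms: formic acid, O=CO (delivered as acetic formic anhydride, CC(=O)OC=O, made in the flask with acetic anhydride)
Why: O-Formylation with a mixed anhydride: the free 4-OH is the nucleophilic phenol while the 2-OH is held in a hydrogen bond to the ester, and the formyl carbonyl is the more electrophilic end of the mixed anhydride; any bis-formate is harmless because step 4 unmasks every formate.

**Step 4 (key step)**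
Reactants: 4 2-chloro-4-iodo-1,3-dimethoxy-5-methylbenzene; 6 methyl 4-(formyloxy)-2-hydroxy-6-methylbenzoate
Product: 8 methyl 4-[(3-chloro-2,4-dimethoxy-6-methylbenzoyl)oxy]-2-hydroxy-6-methylbenzoate, via carbon monoxide 7 (not isolated)
Conditions: Pd(OAc)2 (5 mol%), Xantphos (10 mol%), Et3N (2.5 equiv), 6 (1.5 equiv), MeCN, 80 °C, sealed tube, 16 h
Reagents that add atoms: none
Why: Palladium-catalysed aryloxycarbonylation of an aryl iodide with an aryl formate: the formate carbon, normally an electrophile, is delivered to the electrophilic C–I carbon as an aryloxycarbonyl anion equivalent, because Et3N unmasks 6 to CO 7 and the 4-phenoxide of 5, zerovalent palladium inserts into the C–I bond, CO insertion gives the aroylpalladium species, and the wide-bite-angle Xantphos drives acyl–O reductive elimination, so the aryl–carbonyl C–C bond and the depside C–O bond form together while the chelated 2-OH of ring A stays out.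

**Step 5**
Reactants: 8 methyl 4-[(3-chloro-2,4-dimethoxy-6-methylbenzoyl)oxy]-2-hydroxy-6-methylbenzoate
Product: 9 methyl 4-[(3-chloro-2-hydroxy-4-methoxy-6-methylbenzoyl)oxy]-2-hydroxy-6-methylbenzoate (target)
Conditions: BCl3 (3 equiv, 1 M in CH2Cl2), CH2Cl2, −78 → 0 °C; aq. NaHCO3 work-up
Reagents that add atoms: none
Why: Chelation-directed Lewis-acid ether cleavage: BCl3 binds between the depside carbonyl and the adjacent, out-of-plane 2-methoxy group of ring B and chloride removes that methyl selectively, leaving the 4-methoxy group, the methyl ester and the depside link intact at or below 0 °C; the target has no stereocentre.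

## Compound list

1 | 3,5-dimethoxytoluene (1,3-dimethoxy-5-methylbenzene) | COc1cc(C)cc(OC)c1 | starting material
2 | 4-lithio-3,5-dimethoxytoluene, (2,6-dimethoxy-4-methylphenyl)lithium | [Li]c1c(OC)cc(C)cc1OC | intermediate (not isolated)
3 | 2-chloro-1,3-dimethoxy-5-methylbenzene | COc1cc(C)cc(OC)c1Cl | intermediate
4 | 2-chloro-4-iodo-1,3-dimethoxy-5-methylbenzene | COc1cc(C)c(I)c(OC)c1Cl | intermediate
5 | methyl orsellinate (methyl 2,4-dihydroxy-6-methylbenzoate) | COC(=O)c1c(C)cc(O)cc1O | starting material
6 | methyl 4-(formyloxy)-2-hydroxy-6-methylbenzoate | COC(=O)c1c(C)cc(OC=O)cc1O | intermediate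
7 | carbon monoxide | [C-]#[O+] | intermediate (not isolated)
8 | methyl 4-[(3-chloro-2,4-dimethoxy-6-methylbenzoyl)oxy]-2-hydroxy-6-methylbenzoate | COC(=O)c1c(C)cc(OC(=O)c2c(C)cc(OC)c(Cl)c2OC)cc1O | intermediate
9 | methyl 4-[(3-chloro-2-hydroxy-4-methoxy-6-methylbenzoyl)oxy]-2-hydroxy-6-methylbenzoate | COC(=O)c1c(C)cc(OC(=O)c2c(C)cc(OC)c(Cl)c2O)cc1O | target

## Step count

Total steps: 5. Longest linear sequence: 4 steps (1 → 3 → 4 → 8 → 9; step 3 is a one-step side branch from 5).

## Steps most likely to fail, with fallbacks

**Step 4.** The aroylpalladium intermediate is flanked by OMe and CH3, so capture by the phenoxide may be slow and hydrodeiodination may win. The fallback sets out from 4 and comes back to the route at 8. It separates the C–C event from the C–O event. Iodide 4 is carbonylated with N-formylsaccharin as a solid CO donor and KF (Pd(OAc)2, Xantphos, DMF, 80 °C), so that the smallest nucleophile available, fluoride, captures the hindered acylpalladium and gives 3-chloro-2,4-dimethoxy-6-methylbenzoyl fluoride F1. The compact acyl fluoride then acylates the 4-OH of 5 (K2CO3, cat. DMAP, MeCN, 60 °C) to give 8.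

**Step 5.** BCl3 may cleave the wrong ether or damage the depside link. The fallback sets out from 3 and comes back to the route at 9. It carries the ring B phenol under an acid-labile acetal instead of a methyl ether.
- NaSEt in DMF at 120 °C cleaves one of the two equivalent methyl ethers of 3 to give 2-chloro-3-methoxy-5-methylphenol F2.
- MOMCl and i-Pr2NEt in CH2Cl2 give 2-chloro-1-methoxy-3-(methoxymethoxy)-5-methylbenzene F3.
- n-BuLi/TMEDA in THF at −78 °C lithiates ortho to the stronger OMOM director, giving [3-chloro-4-methoxy-2-(methoxymethoxy)-6-methylphenyl]lithium F4, which iodine converts into 2-chloro-4-iodo-1-methoxy-3-(methoxymethoxy)-5-methylbenzene F5.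
- Coupling of F5 with 6 under the step 4 conditions gives methyl 4-{[3-chloro-4-methoxy-2-(methoxymethoxy)-6-methylbenzoyl]oxy}-2-hydroxy-6-methylbenzoate F6.
- Catalytic HCl in MeOH/CH2Cl2 at rt removes the acetal and gives 9.

**Step 3.** Formate 6 is an activated aryl formate and may hydrolyse or lose CO on isolation. The fallback sets out from 5 and comes back to the route at 8. Compound 6 is skipped and 4, 5 and CO gas (balloon) are combined in a three-component aryloxycarbonylation (Pd(OAc)2, Xantphos, Et3N, toluene, 80 °C). This makes no new compound (F0).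

## Further compounds

F1 | step 4 | 3-chloro-2,4-dimethoxy-6-methylbenzoyl fluoride | COc1cc(C)c(C(F)=O)c(OC)c1Cl
F2 | step 5 | 2-chloro-3-methoxy-5-methylphenol | COc1cc(C)cc(O)c1Cl
F3 | step 5 | 2-chloro-1-methoxy-3-(methoxymethoxy)-5-methylbenzene | COCOc1cc(C)cc(OC)c1Cl
F4 | step 5 | [3-chloro-4-methoxy-2-(methoxymethoxy)-6-methylphenyl]lithium | [Li]c1c(C)cc(OC)c(Cl)c1OCOC
F5 | step 5 | 2-chloro-4-iodo-1-methoxy-3-(methoxymethoxy)-5-methylbenzene | COCOc1c(I)c(C)cc(OC)c1Cl
F6 | step 5 | methyl 4-{[3-chloro-4-methoxy-2-(methoxymethoxy)-6-methylbenzoyl]oxy}-2-hydroxy-6-methylbenzoate | COC(=O)c1c(C)cc(OC(=O)c2c(C)cc(OC)c(Cl)c2OCOC)cc1O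
F0 | step 3 | none | none
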